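The route closes the cyclohexane ring (C5–C10) last, by forming the C7–C8 bond. It exploits the cis γ-hydroxy acid array O6–C6–C7–C11–C12: O6 and C12 are tied as a temporary butenolide ring, whose 3-bromomethyl group (C13) becomes an allylchromium that adds through C7 to the C8 aldehyde. One operation closes the carbocycle, sets C7 cis to O6 and unveils the 11(13)-methylene. C8 is then set by oxidation and face-selective reduction, and the lactone, absent from the target, is finally opened. The precursor is an acyclic aldehyde bearing the C5/C10 stereodiad (enantioselective Ireland–Claisen) and a 5-substituted 3-bromomethylbutenolide.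

Key step: step 14

Remark: elemane locants are used for all compounds (C10 quaternary carbon with CH3 and vinyl C1=C2, C9 ring CH2, C8 acyloxy carbon, C7 bearing C11(=C13)–C12, C6 carbinol, C5 bearing C4(=C3)–C15); TBS = tert-butyldimethylsilyl, TBDPS = tert-butyldiphenylsilyl, TES = triethylsilyl, SEM = 2-(trimethylsilyl)ethoxymethyl; acid 32 and aldehyde 34 are assumed to be purchasable.

Step 1
Reactants: 1 tert-butyl(but-3-yn-1-yloxy)dimethylsilane
Product: 3 (2E)-5-(TBS-oxy)-3-methylpent-2-en-1-ol, via alkenyldimethylalane 2 (not isolated)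
Conditions: Me3Al, Cp2ZrCl2 (cat.), CH2Cl2, 0 °C to rt; then n-BuLi, THF, −78 °C; (CH2O)n, rt; aqueous work-up
Reagents that add atoms: trimethylaluminium, C[Al](C)C; formaldehyde (as paraformaldehyde), C=O
Why: Negishi carboalumination adds methyl and aluminium syn across the terminal alkyne with the metal on the terminal carbon, and the derived alanate is hydroxymethylated with retention, so the (E)-alkene that later defines C10 forms as one geometry; no stereocentre is created.

Step 2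
Reactants: 3 (2E)-5-(TBS-oxy)-3-methylpent-2-en-1-ol; 4 itaconic anhydride
Product: 5 4-{[(2E)-5-(TBS-oxy)-3-methylpent-2-en-1-yl]oxy}-2-methylidene-4-oxobutanoic acid
Conditions: toluene, 80 °C
Reagents that add atoms: none
Why: Anhydride alcoholysis takes place at the non-conjugated, more electrophilic carbonyl, which puts the ester on the CH2 arm (future C6) and leaves the acrylic acid (future C15) free; no base is present, so the exocyclic alkene should not migrate.

Step 3
Reactants: 5 half ester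
Product: 7 (2E)-5-(TBS-oxy)-3-methylpent-2-en-1-yl 3-(hydroxymethyl)but-3-enoate, via mixed isobutyl carbonic anhydride 6 (not isolated)
Conditions: i-BuOCOCl, N-methylmorpholine, THF, −15 °C; then NaBH4, H2O, 0 °C
Reagents that add atoms: none
Why: Mixed-anhydride activation followed by borohydride reduction converts only the carboxylic acid into the primary allylic alcohol (C15), the alkyl ester and silyl ether being inert at 0 °C.

Step 4
Reactants: 7 hydroxy ester
Product: 8 (2E)-5-(TBS-oxy)-3-methylpent-2-en-1-yl 3-[(TBDPS-oxy)methyl]but-3-enoate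
Conditions: TBDPSCl, imidazole, CH2Cl2, 0 °C to rt
Reagents that add atoms: tert-butyl(chloro)diphenylsilane, CC(C)(C)[Si](Cl)(c1ccccc1)c1ccccc1
Why: Standard silylation of the primary alcohol; the TBDPS ether is chosen because it survives the later acidic removal of both TBS ethers.

Step 5
Reactants: 8 allyl ester
Product: 10 (2R,3R)-3-[2-(TBS-oxy)ethyl]-3-methyl-2-[3-(TBDPS-oxy)prop-1-en-2-yl]pent-4-enoic acid (5R,10R), via Z(O)-boron ketene acetal 9 (not isolated)
Conditions: (4S,5S)-2-bromo-4,5-diphenyl-1,3-bis(p-tolylsulfonyl)-1,3,2-diazaborolidine (made in situ from the (S,S)-bis-sulfonamide and BBr3), i-Pr2NEt, CH2Cl2, −78 °C, then −20 to 4 °C; aqueous work-up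
Reagents that add atoms: none
Why: Enantioselective boron-mediated Ireland–Claisen rearrangement: the hindered amine in CH2Cl2 is the pairing expected to give the Z(O) ketene acetal (C4 cis to O–B), the chair transition state with the (E)-allyl unit places C4 and the C9 chain pseudo-equatorial and so fixes the C5/C10 relative configuration, and the C2-symmetric sulfonamide ligands on boron are chosen to expose the enantioface leading to (5R,10R).

Step 6
Reactants: 10 acid
Product: 12 N-methoxy-N-methylamide of acid 10 (5R,10R), via N-acylimidazole 11 (not isolated)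
Conditions: 1,1′-carbonyldiimidazole, CH2Cl2, rt; then MeNHOMe·HCl, rt
Reagents that add atoms: N,O-dimethylhydroxylamine hydrochloride, CNOC.Cl
Why: Amide formation through the acylimidazole needs no strong base, so the C5 centre α to the carbonyl should not be enolised; it provides the chelating amide for clean monoaddition.

Step 7
Reactants: 12 Weinreb amide; 13 tert-butyldimethyl(prop-2-yn-1-yloxy)silane
Product: 15 (5R,6R)-1-(TBS-oxy)-6-[2-(TBS-oxy)ethyl]-6-methyl-5-[3-(TBDPS-oxy)prop-1-en-2-yl]oct-7-en-2-yn-4-one, via lithium acetylide 14 (not isolated)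
Conditions: 13, n-BuLi, THF, −78 °C; then 12, −78 to 0 °C; aqueous NH4Cl
Reagents that add atoms: none
Why: Weinreb ketone synthesis: the acetylide adds once because the chelated tetrahedral adduct persists until the quench; existing stereocentres are untouched.

Step 8
Reactants: 15 ynone
Product: 16 (4S,5R,6R)-1-(TBS-oxy)-6-[2-(TBS-oxy)ethyl]-6-methyl-5-[3-(TBDPS-oxy)prop-1-en-2-yl]oct-7-en-2-yn-4-ol (5R,6S,10R)
Conditions: Ru[(S,S)-TsNCHPhCHPhNH](η6-p-cymene) (3 mol%), i-PrOH, rt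
Reagents that add atoms: none
Why: Noyori asymmetric transfer hydrogenation of an alkynyl ketone: the (S,S)-ligand should deliver hydride to the face that gives the (6S)-propargylic alcohol (alkynyl group in the π-directing position), the same sense as Felkin–Anh attack anti to the quaternary C10.

Step 9
Reactants: 16 propargylic alcohol
Product: 18 (2Z,4S,5R,6R)-2-iodo-1-(TBS-oxy)-6-[2-(TBS-oxy)ethyl]-6-methyl-5-[3-(TBDPS-oxy)prop-1-en-2-yl]octa-2,7-dien-4-ol, via cyclic alkenylalanate 17 (not isolated)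
Conditions: NaAlH2(OCH2CH2OMe)2, THF, 0 °C to rt; then I2, THF, −78 °C
Reagents that add atoms: iodine, II
Why: Hydroxyl-directed trans-hydroalumination: the alkoxide-bound aluminium hydride delivers hydride to C7 and aluminium to C11 within a five-membered alanate, and iodinolysis with retention gives the vinyl iodide with iodine cis to C6.

Step 10
Reactants: 18 vinyl iodide
Product: 19 (5R)-3-[(TBS-oxy)methyl]-5-{(1R,2R)-2-[2-(TBS-oxy)ethyl]-2-methyl-1-[3-(TBDPS-oxy)prop-1-en-2-yl]but-3-en-1-yl}furan-2(5H)-one (5R,6R,10R)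
Conditions: PdCl2(PPh3)2 (5 mol%), CO (1 atm), K2CO3, THF, 45 °C
Reagents that add atoms: carbon monoxide, [C-]#[O+]
Why: Palladium-catalysed carbonylative lactonisation: oxidative addition, CO insertion and capture of the acylpalladium by the cis C6 hydroxyl close the butenolide and install C12; the C6 centre is retained (its descriptor changes only by priority).

Step 11
Reactants: 19 bis-TBS butenolide
Product: 20 (5R)-3-(hydroxymethyl)-5-{(1R,2R)-2-(2-hydroxyethyl)-2-methyl-1-[3-(TBDPS-oxy)prop-1-en-2-yl]but-3-en-1-yl}furan-2(5H)-one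
Conditions: camphorsulfonic acid (cat.), MeOH/CH2Cl2, 0 °C
Reagents that add atoms: none
Why: Acid-catalysed methanolysis cleaves the two primary TBS ethers much faster than the TBDPS ether (selective desilylation).

Step 12
Reactants: 20 diol
Product: 21 (5R)-3-(bromomethyl)-5-{(1R,2R)-2-(2-hydroxyethyl)-2-methyl-1-[3-(TBDPS-oxy)prop-1-en-2-yl]but-3-en-1-yl}furan-2(5H)-one
Conditions: N-bromosuccinimide, Me2S, CH2Cl2, −20 to 0 °C
Reagents that add atoms: N-bromosuccinimide, O=C1CCC(=O)N1Br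
Why: Corey–Kim halogenation: only the allylic alkoxysulfonium ion is displaced by bromide (SN2), the saturated primary alcohol being returned on work-up.

Step 13
Reactants: 21 bromo alcohol
Product: 22 (5R)-3-(bromomethyl)-5-{(1R,2R)-2-methyl-2-(2-oxoethyl)-1-[3-(TBDPS-oxy)prop-1-en-2-yl]but-3-en-1-yl}furan-2(5H)-one
Conditions: Dess–Martin periodinane, NaHCO3, CH2Cl2, rt
Reagents that add atoms: none
Why: Dess–Martin oxidation gives the C8 aldehyde under buffered, non-basic conditions that leave the allylic bromide and the butenolide C6–H untouched.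

Step 14
Reactants: 22 bromomethylbutenolide aldehyde
Product: 24 (5R,6S,7R,8S,10R)-8-hydroxy-15-(TBDPS-oxy)elema-1,3,11(13)-trien-12,6-olide (cis-fused lactone; equatorial C8 alcohol), via allylchromium dichloride 23 (not isolated)
Conditions: CrCl2 (4 equiv), THF, 0.005 M, 0 °C to rt; aqueous work-up
Reagents that add atoms: none
Why: Two equivalents of CrCl2 reduce the C13–Br bond to an allylchromium dichloride whose γ-carbon C7 attacks the C8 aldehyde (SE2′) through a chair-like Zimmerman–Traxler array with the aldehyde oxygen bound to chromium on C13. The closest known reaction type is the Nozaki–Hiyama–Kishi (Barbier-type) allylation of aldehydes by 2-(halomethyl)acrylate-type halides, here intramolecular. The cyclohexane ring C5–C6–C7–C8–C9–C10 closes by a 6-exo-trig addition of the allyl terminus C7 to the carbonyl carbon C8; attack through C13 would need an eight-membered ring. C7 is set by the existing C6 centre, because the three-atom tether C5–C10–C9 can deliver C8 only to the butenolide face that carries C5, so the lactone ends cis-fused (H6 and H7 syn). At C8 the chair array with C9 pseudo-equatorial should favour the equatorial (8S) alcohol, but this centre need not be controlled because both epimers converge at the ketone in step 15. The step needs γ-regioselectivity, cis fusion and chemoselectivity for the C–Br bond over aldehyde, lactone and silyl ether, which ring size, the tether, the mildness of CrCl2 and high dilution secure.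

Step 15
Reactants: 24 cyclised alcohol
Product: 25 (5R,6S,7S,10R)-8-oxo-15-(TBDPS-oxy)elema-1,3,11(13)-trien-12,6-olide
Conditions: Dess–Martin periodinane, NaHCO3, CH2Cl2, 0 °C; used crude
Reagents that add atoms: none
Why: Dess–Martin oxidation removes the C8 stereocentre under neutral conditions; the β,γ-unsaturated ketone is not purified, so the exocyclic alkene should not move into conjugation and C7 should not epimerise.

Step 16
Reactants: 25 ketone
Product: 26 (5R,6S,7R,8R,10R)-8-hydroxy-15-(TBDPS-oxy)elema-1,3,11(13)-trien-12,6-olide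
Conditions: LiAlH(O-t-Bu)3, THF, −78 to −40 °C
Reagents that add atoms: none
Why: Diastereoselective ketone reduction: the bulky hydride is shielded from the ring face carrying the axial C10 vinyl group and the axial lactone oxygen on C6 (both 1,3 to C8) and should attack from the opposite face, giving the axial (8R) alcohol cis to C11 and O6; lactone and acrylate are inert at this temperature.

Step 17
Reactants: 26 lactone alcohol
Product: 27 (5R,6S,7S,8R,10R)-8-(TES-oxy)-15-(TBDPS-oxy)elema-1,3,11(13)-trien-12,6-olide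
Conditions: Et3SiOTf, 2,6-lutidine, CH2Cl2, −78 °C
Reagents that add atoms: triethylsilyl trifluoromethanesulfonate, CC[Si](CC)(CC)OS(=O)(=O)C(F)(F)F
Why: Silyl triflate silylation of the hindered C8 hydroxyl keeps O8 distinguishable from O6 once the lactone is opened.

Step 18
Reactants: 27 TES ether
Product: 29 SEM (5R,6S,7S,8R,10R)-6-hydroxy-8-(TES-oxy)-15-(TBDPS-oxy)elema-1,3,11(13)-trien-12-oate, via lithium carboxylate 28 (not isolated)
Conditions: LiOH·H2O (1.05 equiv), THF/H2O, 0 °C; evaporation; then SEMCl, DMF, 0 °C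
Reagents that add atoms: lithium hydroxide, [Li+].[OH-]; 2-(trimethylsilyl)ethoxymethyl chloride, C[Si](C)(C)CCOCCl
Why: Saponification opens the temporary lactone to the hydroxy carboxylate, which is alkylated on carboxylate oxygen (the hindered O6 alcohol does not react without strong base); all stereocentres are untouched.

Step 19
Reactants: 29 hydroxy SEM ester
Product: 30 SEM (5R,6S,7R,8R,10R)-6-(TBS-oxy)-8-(TES-oxy)-15-(TBDPS-oxy)elema-1,3,11(13)-trien-12-oate
Conditions: t-BuMe2SiOTf, 2,6-lutidine, CH2Cl2, 0 °C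
Reagents that add atoms: tert-butyldimethylsilyl trifluoromethanesulfonate, CC(C)(C)[Si](C)(C)OS(=O)(=O)C(F)(F)F
Why: Silyl triflate silylation of the hindered C6 hydroxyl also removes the only nucleophile able to relactonise onto C12.

Step 20
Reactants: 30 tris-silyl ether
Product: 31 SEM (5R,6S,7R,8R,10R)-8-hydroxy-6-(TBS-oxy)-15-(TBDPS-oxy)elema-1,3,11(13)-trien-12-oate
Conditions: pyridinium p-toluenesulfonate, MeOH/CH2Cl2, 0 °C
Reagents that add atoms: none
Why: Selective solvolysis: a secondary TES ether is cleaved by mild acid in methanol much faster than a secondary TBS or a primary TBDPS ether, so only O8 is freed; the low temperature limits lactonisation of O8 onto C12.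

Step 21
Reactants: 31 C8 alcohol; 32 2-[bis(2,2,2-trifluoroethoxy)phosphoryl]propanoic acid
Product: 33 SEM (5R,6S,7R,8R,10R)-8-{2-[bis(2,2,2-trifluoroethoxy)phosphoryl]propanoyloxy}-6-(TBS-oxy)-15-(TBDPS-oxy)elema-1,3,11(13)-trien-12-oate (epimers at the phosphonate carbon)
Conditions: DCC, DMAP (cat.), CH2Cl2, 0 °C to rt
Reagents that add atoms: none
Why: Steglich esterification: the α-phosphono acid reacts through its O-acylisourea with ketene-like reactivity, which suits the hindered C8 hydroxyl; the new phosphonate-bearing centre is lost in the next step.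

Step 22
Reactants: 33 phosphonate ester; 34 2-oxoethyl acetate
Product: 36 SEM (5R,6S,7R,8R,10R)-8-[(2Z)-4-acetoxy-2-methylbut-2-enoyloxy]-6-(TBS-oxy)-15-(TBDPS-oxy)elema-1,3,11(13)-trien-12-oate, via potassium phosphonate enolate 35 (not isolated)
Conditions: KN(SiMe3)2, 18-crown-6, THF, −78 °C; then 34, −78 °C
Reagents that add atoms: none
Why: Still–Gennari olefination: with the electron-poor bis(trifluoroethyl) phosphonate and a crown-separated potassium enolate, elimination from the kinetic adduct outruns its equilibration, which should give the (Z)-trisubstituted enoate (carbonyl cis to CH2OAc).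

Step 23
Reactants: 36 protected target
Product: 37 (5R,6S,7S,8R,10R)-8-[(2Z)-4-acetoxy-2-methylbut-2-enoyloxy]-6,15-dihydroxyelema-1,3,11(13)-trien-12-oic acid (target)
Conditions: TASF [(Me2N)3S][Me3SiF2], DMF, 0 °C to rt; aqueous NaH2PO4 work-up
Reagents that add atoms: none
Why: Fluoride-mediated global deprotection: the SEM ester should fragment first to the carboxylate, which cannot lactonise, the two silyl ethers follow, and the buffered work-up protonates the acid without conditions strong enough to close the lactone.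

Compound list
1 | tert-butyl(but-3-yn-1-yloxy)dimethylsilane | C#CCCO[Si](C)(C)C(C)(C)C | starting material
2 | (E)-[4-(TBS-oxy)-2-methylbut-1-en-1-yl]dimethylalane | C/C(CCO[Si](C)(C)C(C)(C)C)=C\[Al](C)C | intermediate
3 | (2E)-5-(TBS-oxy)-3-methylpent-2-en-1-ol | C/C(CCO[Si](C)(C)C(C)(C)C)=C\CO | intermediate
4 | itaconic anhydride (3-methylideneoxolane-2,5-dione) | C=C1CC(=O)OC1=O | starting material
5 | 4-{[(2E)-5-(TBS-oxy)-3-methylpent-2-en-1-yl]oxy}-2-methylidene-4-oxobutanoic acid | C=C(CC(=O)OC/C=C(\C)CCO[Si](C)(C)C(C)(C)C)C(=O)O | intermediate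
6 | mixed isobutyl carbonic anhydride of acid 5 | C=C(CC(=O)OC/C=C(\C)CCO[Si](C)(C)C(C)(C)C)C(=O)OC(=O)OCC(C)C | intermediate
7 | (2E)-5-(TBS-oxy)-3-methylpent-2-en-1-yl 3-(hydroxymethyl)but-3-enoate | C=C(CO)CC(=O)OC/C=C(\C)CCO[Si](C)(C)C(C)(C)C | intermediate
8 | (2E)-5-(TBS-oxy)-3-methylpent-2-en-1-yl 3-[(TBDPS-oxy)methyl]but-3-enoate | C=C(CO[Si](c1ccccc1)(c1ccccc1)C(C)(C)C)CC(=O)OC/C=C(\C)CCO[Si](C)(C)C(C)(C)C | intermediate
9 | Z(O)-boron ketene acetal of 8 with the (4S,5S)-4,5-diphenyl-1,3-ditosyl-1,3,2-diazaborolidin-2-yl group on oxygen | C=C(CO[Si](c1ccccc1)(c1ccccc1)C(C)(C)C)/C=C(\OB1N(S(=O)(=O)c2ccc(C)cc2)[C@@H](c2ccccc2)[C@H](c2ccccc2)N1S(=O)(=O)c1ccc(C)cc1)OC/C=C(\C)CCO[Si](C)(C)C(C)(C)C | intermediate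
10 | (2R,3R)-3-[2-(TBS-oxy)ethyl]-3-methyl-2-[3-(TBDPS-oxy)prop-1-en-2-yl]pent-4-enoic acid (5R,10R) | C=C[C@@](C)(CCO[Si](C)(C)C(C)(C)C)[C@H](C(=C)CO[Si](c1ccccc1)(c1ccccc1)C(C)(C)C)C(=O)O | intermediate
11 | N-acylimidazole of acid 10 | C=C[C@@](C)(CCO[Si](C)(C)C(C)(C)C)[C@H](C(=C)CO[Si](c1ccccc1)(c1ccccc1)C(C)(C)C)C(=O)n1ccnc1 | intermediate
12 | (2R,3R)-N-methoxy-N-methyl-3-[2-(TBS-oxy)ethyl]-3-methyl-2-[3-(TBDPS-oxy)prop-1-en-2-yl]pent-4-enamide | C=C[C@@](C)(CCO[Si](C)(C)C(C)(C)C)[C@H](C(=C)CO[Si](c1ccccc1)(c1ccccc1)C(C)(C)C)C(=O)N(C)OC | intermediate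
13 | tert-butyldimethyl(prop-2-yn-1-yloxy)silane | C#CCO[Si](C)(C)C(C)(C)C | starting material
14 | [3-(TBS-oxy)prop-1-yn-1-yl]lithium | [Li]C#CCO[Si](C)(C)C(C)(C)C | intermediate
15 | (5R,6R)-1-(TBS-oxy)-6-[2-(TBS-oxy)ethyl]-6-methyl-5-[3-(TBDPS-oxy)prop-1-en-2-yl]oct-7-en-2-yn-4-one | C=C[C@@](C)(CCO[Si](C)(C)C(C)(C)C)[C@H](C(=C)CO[Si](c1ccccc1)(c1ccccc1)C(C)(C)C)C(=O)C#CCO[Si](C)(C)C(C)(C)C | intermediate
16 | (4S,5R,6R)-1-(TBS-oxy)-6-[2-(TBS-oxy)ethyl]-6-methyl-5-[3-(TBDPS-oxy)prop-1-en-2-yl]oct-7-en-2-yn-4-ol (5R,6S,10R) | C=C[C@@](C)(CCO[Si](C)(C)C(C)(C)C)[C@H](C(=C)CO[Si](c1ccccc1)(c1ccccc1)C(C)(C)C)[C@H](O)C#CCO[Si](C)(C)C(C)(C)C | intermediate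
17 | sodium 2,2-bis(2-methoxyethoxy)-2,5-dihydro-1,2-oxaluminol-2-uide formed from 16 (Al on C11, O6 on Al) | C=C[C@@](C)(CCO[Si](C)(C)C(C)(C)C)[C@H](C(=C)CO[Si](c1ccccc1)(c1ccccc1)C(C)(C)C)[C@@H]1O[Al-](OCCOC)(OCCOC)C(CO[Si](C)(C)C(C)(C)C)=C1.[Na+] | intermediate
18 | (2Z,4S,5R,6R)-2-iodo-1-(TBS-oxy)-6-[2-(TBS-oxy)ethyl]-6-methyl-5-[3-(TBDPS-oxy)prop-1-en-2-yl]octa-2,7-dien-4-ol | C=C[C@@](C)(CCO[Si](C)(C)C(C)(C)C)[C@H](C(=C)CO[Si](c1ccccc1)(c1ccccc1)C(C)(C)C)[C@H](O)/C=C(\I)CO[Si](C)(C)C(C)(C)C | intermediate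
19 | (5R)-3-[(TBS-oxy)methyl]-5-{(1R,2R)-2-[2-(TBS-oxy)ethyl]-2-methyl-1-[3-(TBDPS-oxy)prop-1-en-2-yl]but-3-en-1-yl}furan-2(5H)-one | C=C[C@@](C)(CCO[Si](C)(C)C(C)(C)C)[C@H](C(=C)CO[Si](c1ccccc1)(c1ccccc1)C(C)(C)C)[C@@H]1OC(=O)C(CO[Si](C)(C)C(C)(C)C)=C1 | intermediate
20 | (5R)-3-(hydroxymethyl)-5-{(1R,2R)-2-(2-hydroxyethyl)-2-methyl-1-[3-(TBDPS-oxy)prop-1-en-2-yl]but-3-en-1-yl}furan-2(5H)-one | C=C[C@@](C)(CCO)[C@H](C(=C)CO[Si](c1ccccc1)(c1ccccc1)C(C)(C)C)[C@@H]1OC(=O)C(CO)=C1 | intermediate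
21 | (5R)-3-(bromomethyl)-5-{(1R,2R)-2-(2-hydroxyethyl)-2-methyl-1-[3-(TBDPS-oxy)prop-1-en-2-yl]but-3-en-1-yl}furan-2(5H)-one | C=C[C@@](C)(CCO)[C@H](C(=C)CO[Si](c1ccccc1)(c1ccccc1)C(C)(C)C)[C@@H]1OC(=O)C(CBr)=C1 | intermediate
22 | (5R)-3-(bromomethyl)-5-{(1R,2R)-2-methyl-2-(2-oxoethyl)-1-[3-(TBDPS-oxy)prop-1-en-2-yl]but-3-en-1-yl}furan-2(5H)-one | C=C[C@@](C)(CC=O)[C@H](C(=C)CO[Si](c1ccccc1)(c1ccccc1)C(C)(C)C)[C@@H]1OC(=O)C(CBr)=C1 | intermediate
23 | allylchromium dichloride from 22 (CrCl2 on C13) | C=C[C@@](C)(CC=O)[C@H](C(=C)CO[Si](c1ccccc1)(c1ccccc1)C(C)(C)C)[C@@H]1OC(=O)C(C[Cr](Cl)Cl)=C1 | intermediate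
24 | (5R,6S,7R,8S,10R)-8-hydroxy-15-(TBDPS-oxy)elema-1,3,11(13)-trien-12,6-olide | C=C[C@@]1(C)C[C@H](O)[C@@H](C(=C)C(=O)O2)[C@@H]2[C@H]1C(=C)CO[Si](c1ccccc1)(c1ccccc1)C(C)(C)C | intermediate
25 | (5R,6S,7S,10R)-8-oxo-15-(TBDPS-oxy)elema-1,3,11(13)-trien-12,6-olide | C=C[C@@]1(C)CC(=O)[C@@H](C(=C)C(=O)O2)[C@@H]2[C@H]1C(=C)CO[Si](c1ccccc1)(c1ccccc1)C(C)(C)C | intermediate
26 | (5R,6S,7R,8R,10R)-8-hydroxy-15-(TBDPS-oxy)elema-1,3,11(13)-trien-12,6-olide | C=C[C@@]1(C)C[C@@H](O)[C@@H](C(=C)C(=O)O2)[C@@H]2[C@H]1C(=C)CO[Si](c1ccccc1)(c1ccccc1)C(C)(C)C | intermediate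
27 | (5R,6S,7S,8R,10R)-8-(TES-oxy)-15-(TBDPS-oxy)elema-1,3,11(13)-trien-12,6-olide | C=C[C@@]1(C)C[C@@H](O[Si](CC)(CC)CC)[C@@H](C(=C)C(=O)O2)[C@@H]2[C@H]1C(=C)CO[Si](c1ccccc1)(c1ccccc1)C(C)(C)C | intermediate
28 | lithium (5R,6S,7S,8R,10R)-6-hydroxy-8-(TES-oxy)-15-(TBDPS-oxy)elema-1,3,11(13)-trien-12-oate | C=C[C@@]1(C)C[C@@H](O[Si](CC)(CC)CC)[C@@H](C(=C)C(=O)[O-])[C@@H](O)[C@H]1C(=C)CO[Si](c1ccccc1)(c1ccccc1)C(C)(C)C.[Li+] | intermediate
29 | SEM (5R,6S,7S,8R,10R)-6-hydroxy-8-(TES-oxy)-15-(TBDPS-oxy)elema-1,3,11(13)-trien-12-oate | C=C[C@@]1(C)C[C@@H](O[Si](CC)(CC)CC)[C@@H](C(=C)C(=O)OCOCC[Si](C)(C)C)[C@@H](O)[C@H]1C(=C)CO[Si](c1ccccc1)(c1ccccc1)C(C)(C)C | intermediate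
30 | SEM (5R,6S,7R,8R,10R)-6-(TBS-oxy)-8-(TES-oxy)-15-(TBDPS-oxy)elema-1,3,11(13)-trien-12-oate | C=C[C@@]1(C)C[C@@H](O[Si](CC)(CC)CC)[C@@H](C(=C)C(=O)OCOCC[Si](C)(C)C)[C@@H](O[Si](C)(C)C(C)(C)C)[C@H]1C(=C)CO[Si](c1ccccc1)(c1ccccc1)C(C)(C)C | intermediate
31 | SEM (5R,6S,7R,8R,10R)-8-hydroxy-6-(TBS-oxy)-15-(TBDPS-oxy)elema-1,3,11(13)-trien-12-oate | C=C[C@@]1(C)C[C@@H](O)[C@@H](C(=C)C(=O)OCOCC[Si](C)(C)C)[C@@H](O[Si](C)(C)C(C)(C)C)[C@H]1C(=C)CO[Si](c1ccccc1)(c1ccccc1)C(C)(C)C | intermediate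
32 | 2-[bis(2,2,2-trifluoroethoxy)phosphoryl]propanoic acid | CC(C(=O)O)P(=O)(OCC(F)(F)F)OCC(F)(F)F | starting material
33 | SEM (5R,6S,7R,8R,10R)-8-{2-[bis(2,2,2-trifluoroethoxy)phosphoryl]propanoyloxy}-6-(TBS-oxy)-15-(TBDPS-oxy)elema-1,3,11(13)-trien-12-oate | C=C[C@@]1(C)C[C@@H](OC(=O)C(C)P(=O)(OCC(F)(F)F)OCC(F)(F)F)[C@@H](C(=C)C(=O)OCOCC[Si](C)(C)C)[C@@H](O[Si](C)(C)C(C)(C)C)[C@H]1C(=C)CO[Si](c1ccccc1)(c1ccccc1)C(C)(C)C | intermediate
34 | 2-oxoethyl acetate | CC(=O)OCC=O | starting material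
35 | potassium enolate of phosphonate ester 33 | C=C[C@@]1(C)C[C@@H](OC(=O)[C-](C)P(=O)(OCC(F)(F)F)OCC(F)(F)F)[C@@H](C(=C)C(=O)OCOCC[Si](C)(C)C)[C@@H](O[Si](C)(C)C(C)(C)C)[C@H]1C(=C)CO[Si](c1ccccc1)(c1ccccc1)C(C)(C)C.[K+] | intermediate
36 | SEM (5R,6S,7R,8R,10R)-8-[(2Z)-4-acetoxy-2-methylbut-2-enoyloxy]-6-(TBS-oxy)-15-(TBDPS-oxy)elema-1,3,11(13)-trien-12-oate | C=C[C@@]1(C)C[C@@H](OC(=O)/C(C)=C\COC(C)=O)[C@@H](C(=C)C(=O)OCOCC[Si](C)(C)C)[C@@H](O[Si](C)(C)C(C)(C)C)[C@H]1C(=C)CO[Si](c1ccccc1)(c1ccccc1)C(C)(C)C | intermediate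
37 | (5R,6S,7S,8R,10R)-8-[(2Z)-4-acetoxy-2-methylbut-2-enoyloxy]-6,15-dihydroxyelema-1,3,11(13)-trien-12-oic acid | C=C[C@@]1(C)C[C@@H](OC(=O)/C(C)=C\COC(C)=O)[C@@H](C(=C)C(=O)O)[C@@H](O)[C@H]1C(=C)CO | target

Total step count: 23. Longest linear sequence: 23 steps (1 to 37); compounds 4, 13, 32 and 34 enter as purchased reagents.

Steps most likely to fail

Step 14 (key ring closure). The allylchromium may be protonated or couple intermolecularly instead of closing the ring, or may react through C13. The fallback replaces the metal-centred closed transition state by a Lewis-acid-triggered allylsilane addition. It sets out from 21: palladium-catalysed silylation (Me3SiSiMe3, Pd(dba)2 cat., THF) should give the allylsilane alcohol F1, and Dess–Martin oxidation the allylsilane aldehyde F2. BF3·OEt2 in CH2Cl2 at −78 °C should then close the C7–C8 bond by an anti-SE2′ Hosomi–Sakurai reaction, again on the butenolide face that carries C5. Both C8 epimers converge at ketone 25, so the fallback returns to the route at 24.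

Step 5 (Ireland–Claisen rearrangement). Enolate geometry may leak or enantioface discrimination may be incomplete, leaving the C10 epimer or the enantiomer in the acid. The fallback replaces reagent control by classical resolution. It sets out from stereochemically impure 10: the acid is converted with 1-phenylethylamine, its enantiomer chosen to crystallise with (5R,10R)-10, into the 1-phenylethylammonium salt F3, which is recrystallised to constant rotation and then acidified with cold aqueous KHSO4, returning to 10.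

Step 23 (global deprotection). Under basic fluoride the freed O6 alkoxide may relactonise onto C12 before the ester has fragmented, the acyl group may migrate from O8 to O6, or the acetate may be lost. The fallback uses two non-basic operations. It sets out from 36: MgBr2·OEt2 in CH2Cl2 should cleave only the SEM ester and give the bis-silylated acid F4. HF·pyridine buffered with pyridine in THF then removes both silyl ethers under weakly acidic conditions and arrives at 37.

Further compounds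
F1 | step 14 | (5R)-5-{(1R,2R)-2-(2-hydroxyethyl)-2-methyl-1-[3-(TBDPS-oxy)prop-1-en-2-yl]but-3-en-1-yl}-3-[(trimethylsilyl)methyl]furan-2(5H)-one | C=C[C@@](C)(CCO)[C@H](C(=C)CO[Si](c1ccccc1)(c1ccccc1)C(C)(C)C)[C@@H]1OC(=O)C(C[Si](C)(C)C)=C1
F2 | step 14 | (5R)-5-{(1R,2R)-2-methyl-2-(2-oxoethyl)-1-[3-(TBDPS-oxy)prop-1-en-2-yl]but-3-en-1-yl}-3-[(trimethylsilyl)methyl]furan-2(5H)-one | C=C[C@@](C)(CC=O)[C@H](C(=C)CO[Si](c1ccccc1)(c1ccccc1)C(C)(C)C)[C@@H]1OC(=O)C(C[Si](C)(C)C)=C1
F3 | step 5 | 1-phenylethylammonium salt of acid 10 (amine stereochemistry not shown) | C=C[C@@](C)(CCO[Si](C)(C)C(C)(C)C)[C@H](C(=C)CO[Si](c1ccccc1)(c1ccccc1)C(C)(C)C)C(=O)[O-].CC([NH3+])c1ccccc1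
F4 | step 23 | (5R,6S,7R,8R,10R)-8-[(2Z)-4-acetoxy-2-methylbut-2-enoyloxy]-6-(TBS-oxy)-15-(TBDPS-oxy)elema-1,3,11(13)-trien-12-oic acid | C=C[C@@]1(C)C[C@@H](OC(=O)/C(C)=C\COC(C)=O)[C@@H](C(=C)C(=O)O)[C@@H](O[Si](C)(C)C(C)(C)C)[C@H]1C(=C)CO[Si](c1ccccc1)(c1ccccc1)C(C)(C)C
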